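**Plan**

- Retrosynthesis: the methyl ester C–O bond is cut first, back to a meso cyclic anhydride. Then the two cyclobutane bonds are cut, CH(CO2Me)–CH(CO2H) and C(Me)(pyranonyl)–C(Me)(pyranonyl). This leaves the symmetric anhydride of one achiral acid, (2E)-3-(4-methoxy-3-methyl-2-oxo-2H-pyran-6-yl)but-2-enoic acid, which is cut at its C=C bond and at the pyranone lactone.
- Enabling feature: the two carboxyl carbons sit cis on adjacent cyclobutane carbons, so they can be tied through one oxygen as a five-membered oxolane-2,5-dione ring (a 3-oxabicyclo[3.2.0]heptane-2,4-dione). The core has a latent mirror plane (both pyranone rings on one face, both C-methyls and both carboxyls on the other), so this bicycle is meso and is the head-to-head dimer of one enoic acid.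
- Forward: pyranone ring (dianion acylation, lactonization, O-methylation), side chain (aldol, elimination, ester cleavage), union of two acids as the anhydride. One photochemical event then closes the anhydride ring through the CH–CH bond and the cyclobutane ring through the bond between the quaternary carbons. The anhydride ring is finally opened with methanol.
- Stereochemistry: the cis ring fusion comes from the anhydride tether. The two quaternary centres come from collapse of a 1,4-biradical with both pyranone rings on the convex face. The absolute configuration comes from quinidine-mediated, enantiotopic-group-selective methanolysis of the meso anhydride.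

Key step: step 8

Remark: tert-butyl glyoxylate (6) is taken as a commercial reagent and is distilled to the monomer before use.

**Step 1**
Reactants: 1 ethyl 2-methyl-3-oxobutanoate; 2 N-methoxy-N-methylpropanamide
Product: 3 ethyl 2-methyl-3,5-dioxoheptanoate (racemic, keto/enol mixture)
Conditions: NaH, THF, 0 °C; n-BuLi, 0 °C; then 2, −78 °C to 0 °C; aq. HCl
Reagents that add atoms: none
Why: γ-Acylation of the 1,3-dianion of a β-keto ester by an N-methoxy-N-methylamide (Claisen-type condensation, Weinreb ketone synthesis) should be clean because the more basic terminal carbanion reacts first and the chelated tetrahedral intermediate prevents over-addition; the stereocentre of 3 is lost in step 2.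

**Step 2**
Reactants: 3 ethyl 2-methyl-3,5-dioxoheptanoate
Product: 4 6-ethyl-4-hydroxy-3-methyl-2H-pyran-2-one
Conditions: DBU, toluene, reflux; aq. HCl
Reagents that add atoms: none
Why: Base-mediated enol lactonization of a 3,5-diketo ester (6-exo-trig acyl substitution with loss of ethanol) is the standard closure of a 4-hydroxy-2-pyranone ring.

**Step 3**
Reactants: 4 6-ethyl-4-hydroxy-3-methyl-2H-pyran-2-one
Product: 5 6-ethyl-4-methoxy-3-methyl-2H-pyran-2-one
Conditions: Me2SO4, K2CO3, acetone, reflux
Reagents that add atoms: dimethyl sulfate, COS(=O)(=O)OC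
Why: O-Methylation of the vinylogous acid under K2CO3 (Williamson-type etherification) should favour the 4-methoxy-2-pyranone over the isomeric 2-methoxy-4-pyranone, as is usual for 3-alkyl-4-hydroxy-2-pyranones.

**Step 4**
Reactants: 5 6-ethyl-4-methoxy-3-methyl-2H-pyran-2-one; 6 tert-butyl 2-oxoacetate (tert-butyl glyoxylate)
Product: 7 tert-butyl 2-hydroxy-3-(4-methoxy-3-methyl-2-oxo-2H-pyran-6-yl)butanoate (racemic mixture of diastereomers)
Conditions: LiN(iPr)2, THF, −78 °C; then 6, −78 °C; aq. NH4Cl
Reagents that add atoms: none
Why: Kinetic deprotonation of a 6-alkyl-4-methoxy-2-pyranone takes place at the 6-alkyl α-carbon (vinylogous enolate), and this anion should add to the unhindered aldehyde in an aldol addition; the two new stereocentres form unselectively and are both removed in step 5.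

**Step 5**
Reactants: 7 tert-butyl 2-hydroxy-3-(4-methoxy-3-methyl-2-oxo-2H-pyran-6-yl)butanoate
Product: 9 tert-butyl (2E)-3-(4-methoxy-3-methyl-2-oxo-2H-pyran-6-yl)but-2-enoate, via mesylate 8 (not isolated)
Conditions: MsCl, Et3N, CH2Cl2, 0 °C; then DBU, 0 °C to rt
Reagents that add atoms: methanesulfonyl chloride, CS(=O)(=O)Cl (its atoms are carried only by intermediate 8 and leave again in the elimination)
Why: Mesylation followed by base-induced 1,2-elimination (E1cB-like, through the pyranone-stabilized carbanion) should give the conjugated enoate, with the E isomer favoured thermodynamically because the pyranone ring then lies trans to the ester; the alkene geometry is in any case not carried through step 8.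

**Step 6**
Reactants: 9 tert-butyl (2E)-3-(4-methoxy-3-methyl-2-oxo-2H-pyran-6-yl)but-2-enoate
Product: 10 (2E)-3-(4-methoxy-3-methyl-2-oxo-2H-pyran-6-yl)but-2-enoic acid
Conditions: CF3CO2H/CH2Cl2 (1:4), rt
Reagents that add atoms: none
Why: Acidolysis of the tert-butyl ester (loss of the tert-butyl cation as 2-methylpropene) should free the acid without exposing the base-sensitive pyranone lactone to hydroxide.

**Step 7**
Reactants: 10 (2E)-3-(4-methoxy-3-methyl-2-oxo-2H-pyran-6-yl)but-2-enoic acid (two molecules)
Product: 11 (2E)-3-(4-methoxy-3-methyl-2-oxo-2H-pyran-6-yl)but-2-enoic anhydride (symmetric, both alkenes E)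
Conditions: DCC (0.5 equiv per acid), dry CH2Cl2, 0 °C to rt; filtration under argon, used crude
Reagents that add atoms: none
Why: Carbodiimide-mediated dehydration of two molecules of acid (an O-acylisourea attacked by a second carboxylate) is the standard preparation of a symmetrical anhydride and leaves only insoluble urea to filter off.

**Step 8**
Reactants: 11 (2E)-3-(4-methoxy-3-methyl-2-oxo-2H-pyran-6-yl)but-2-enoic anhydride
Product: 13 (1R,5S,6R,7S)-6,7-bis(4-methoxy-3-methyl-2-oxo-2H-pyran-6-yl)-6,7-dimethyl-3-oxabicyclo[3.2.0]heptane-2,4-dione (meso; methyls cis to the anhydride ring, pyranone rings trans to it), via triplet 1,4-biradical 12 (not isolated)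
Conditions: [Ir(dF(CF3)ppy)2(dtbbpy)]PF6 (1 mol %), degassed dry CH2Cl2 (0.01 M), blue LEDs (450 nm), rt
Reagents that add atoms: none
Why: Proposed new method: triplet energy transfer from the excited iridium complex to one pyranonyl enoate should give a 1,2-biradical whose α-carbon adds to the α-carbon of the second enoate, forming the bond between the two CH carbons and leaving two tertiary, pyranone-delocalized radicals (12), which after intersystem crossing combine to form the bond between the two quaternary carbons. The closest known reaction type is the sensitized intramolecular [2+2] photocycloaddition of 1,6-dienes such as tethered bis-cinnamates, bis-enones and diacryloyl imides, together with the fast radical ring closure across an anhydride link that underlies cyclopolymerization of acrylic anhydrides; it has not been shown for an acyclic enoic anhydride. The oxolane-2,5-dione ring closes 5-exo-trig (rule of five) and the cyclobutane ring closes by radical–radical recombination of the 1,4-biradical. The two CH centres must be cis because a trans fusion of the five-membered anhydride ring onto a cyclobutane is prohibitively strained, and at each quaternary centre the larger pyranone ring should take the convex face and the methyl the concave face next to the anhydride carbonyls, which gives the meso isomer with methyls and carbonyls all cis. The step needs head-to-head regioselectivity (secured by the three-atom tether and by the stability of the doubly tertiary biradical over any crossed or pyranone-ring adduct) and diastereoselectivity at the quaternary carbons (independent of alkene geometry, since E and Z enoates converge on 12). Visible-light sensitization avoids direct excitation of the pyranone rings.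

**Step 9**
Reactants: 13 (1R,5S,6R,7S)-6,7-bis(4-methoxy-3-methyl-2-oxo-2H-pyran-6-yl)-6,7-dimethyl-3-oxabicyclo[3.2.0]heptane-2,4-dione
Product: 14 (1S,2R,3S,4R)-4-(methoxycarbonyl)-2,3-bis(4-methoxy-3-methyl-2-oxo-2H-pyran-6-yl)-2,3-dimethylcyclobutane-1-carboxylic acid (target)
Conditions: quinidine (1.1 equiv), MeOH (5 equiv), toluene/CH2Cl2, −45 °C; then 1 M HCl
Reagents that add atoms: methanol, CO
Why: Cinchona alkaloid-mediated alcoholysis of a meso cyclic anhydride (enantiotopic-group-selective desymmetrization by general-base catalysis) should deliver methanol to the carbonyl on the carbon that becomes C4 (R), so all four stereocentres emerge as one enantiomer; quinidine is chosen by analogy with the sense it shows for simple cis-fused bicyclic succinic anhydrides, this sense has to be confirmed on the present substrate, and quinine would give the antipode.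

**Compound list**

1 | ethyl 2-methyl-3-oxobutanoate (racemic) | CCOC(=O)C(C)C(C)=O | starting material
2 | N-methoxy-N-methylpropanamide | CCC(=O)N(C)OC | starting material
3 | ethyl 2-methyl-3,5-dioxoheptanoate (racemic) | CCC(=O)CC(=O)C(C)C(=O)OCC | intermediate
4 | 6-ethyl-4-hydroxy-3-methyl-2H-pyran-2-one | CCc1cc(O)c(C)c(=O)o1 | intermediate
5 | 6-ethyl-4-methoxy-3-methyl-2H-pyran-2-one | CCc1cc(OC)c(C)c(=O)o1 | intermediate
6 | tert-butyl 2-oxoacetate (tert-butyl glyoxylate) | O=CC(=O)OC(C)(C)C | starting material
7 | tert-butyl 2-hydroxy-3-(4-methoxy-3-methyl-2-oxo-2H-pyran-6-yl)butanoate (diastereomer mixture) | CC(C(O)C(=O)OC(C)(C)C)c1cc(OC)c(C)c(=O)o1 | intermediate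
8 | tert-butyl 2-(methanesulfonyloxy)-3-(4-methoxy-3-methyl-2-oxo-2H-pyran-6-yl)butanoate (diastereomer mixture, not isolated) | CC(C(OS(C)(=O)=O)C(=O)OC(C)(C)C)c1cc(OC)c(C)c(=O)o1 | intermediate
9 | tert-butyl (2E)-3-(4-methoxy-3-methyl-2-oxo-2H-pyran-6-yl)but-2-enoate | C/C(=C\C(=O)OC(C)(C)C)c1cc(OC)c(C)c(=O)o1 | intermediate
10 | (2E)-3-(4-methoxy-3-methyl-2-oxo-2H-pyran-6-yl)but-2-enoic acid | C/C(=C\C(=O)O)c1cc(OC)c(C)c(=O)o1 | intermediate
11 | (2E)-3-(4-methoxy-3-methyl-2-oxo-2H-pyran-6-yl)but-2-enoic anhydride | C/C(=C\C(=O)OC(=O)/C=C(\C)c1cc(OC)c(C)c(=O)o1)c1cc(OC)c(C)c(=O)o1 | intermediate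
12 | cis-oxolane-2,5-dione carrying at C3 and at C4 a 1-(4-methoxy-3-methyl-2-oxo-2H-pyran-6-yl)ethyl radical centre (triplet 1,4-biradical, not isolated) | O1C(=O)[C@@H]([C](C)c2cc(OC)c(C)c(=O)o2)[C@H](C1=O)[C](C)c1cc(OC)c(C)c(=O)o1 | intermediate
13 | (1R,5S,6R,7S)-6,7-bis(4-methoxy-3-methyl-2-oxo-2H-pyran-6-yl)-6,7-dimethyl-3-oxabicyclo[3.2.0]heptane-2,4-dione (meso) | O1C(=O)[C@@H]2[C@H](C1=O)[C@@](C)(c1cc(OC)c(C)c(=O)o1)[C@@]2(C)c1cc(OC)c(C)c(=O)o1 | intermediate
14 | (1S,2R,3S,4R)-4-(methoxycarbonyl)-2,3-bis(4-methoxy-3-methyl-2-oxo-2H-pyran-6-yl)-2,3-dimethylcyclobutane-1-carboxylic acid | COC(=O)[C@@H]1[C@H](C(=O)O)[C@@](C)(c2cc(OC)c(C)c(=O)o2)[C@@]1(C)c1cc(OC)c(C)c(=O)o1 | target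

**Step count and risks**

Total step count: 9. Longest linear sequence: 9 steps (1 to 14; two molecules of 10 are joined in step 7).

Steps most likely to fail:

1. Step 8 (Proposed new method). The hindered biradical may revert to the dienes or disproportionate by hydrogen transfer from a methyl group instead of closing between two quaternary carbons. Facial selectivity at the quaternary centres may be poor. The acyclic anhydride may hydrolyse before it cyclizes.
Fallback, from 10 back to 13, by known template-directed solid-state chemistry. Acid 10 is esterified twice with naphthalene-1,8-diol (EDC hydrochloride, DMAP, CH2Cl2) to give naphthalene-1,8-diyl bis[(2E)-3-(4-methoxy-3-methyl-2-oxo-2H-pyran-6-yl)but-2-enoate] F1, in which the peri-diol holds the two enoates parallel and head to head. Irradiation of crystalline F1 at 365 nm should give, by a topochemical [2+2] photodimerization that retains the E geometry, the cyclic naphthalene-1,8-diyl cyclobutane-1,2-dicarboxylate F2. Mild hydrolysis of the two aryl esters (LiOH, THF/H2O, 0 °C) should give the meso diacid (1R,2S,3R,4S)-3,4-bis(4-methoxy-3-methyl-2-oxo-2H-pyran-6-yl)-3,4-dimethylcyclobutane-1,2-dicarboxylic acid F3. Dehydration with acetic anhydride at 60 °C returns to 13.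

2. Step 9. Methanolysis at the congested carbonyls may be slow, and discrimination between the two enantiotopic carbonyls may be low or of the opposite sense.
Fallback, from 13 back to 14, by resolution through covalent diastereomers. Unselective methanolysis of 13 (MeOH, catalytic DMAP, CH2Cl2) should give 14 together with an equal amount of its enantiomer, (1R,2S,3R,4S)-4-(methoxycarbonyl)-2,3-bis(4-methoxy-3-methyl-2-oxo-2H-pyran-6-yl)-2,3-dimethylcyclobutane-1-carboxylic acid F4. Steglich esterification of the mixture with (S)-1-(4-methoxyphenyl)ethanol (DCC, DMAP) gives the (1S)-1-(4-methoxyphenyl)ethyl ester of 14 F5 and the (1S)-1-(4-methoxyphenyl)ethyl ester of the enantiomer F6, which are separated by chromatography or crystallization. Acidolysis of F5 (CF3CO2H, Et3SiH, CH2Cl2, 0 °C) returns 14.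

3. Step 5. The α-mesyloxy ester may undergo substitution by chloride or DBU instead of elimination, or eliminate to a deconjugated isomer.
Fallback, from 5 back to 9, bypassing steps 4 and 5. Riley oxidation of the activated methylene of the 6-ethyl group of 5 (SeO2, 1,4-dioxane, reflux) should give 6-acetyl-4-methoxy-3-methyl-2H-pyran-2-one F7. Horner–Wadsworth–Emmons olefination of F7 with tert-butyl diethylphosphonoacetate (NaH, THF, 0 °C to rt) then gives 9.

**Further compounds**

F1 | step 8 | naphthalene-1,8-diyl bis[(2E)-3-(4-methoxy-3-methyl-2-oxo-2H-pyran-6-yl)but-2-enoate] | C/C(=C\C(=O)Oc1cccc2cccc(OC(=O)/C=C(\C)c3cc(OC)c(C)c(=O)o3)c12)c1cc(OC)c(C)c(=O)o1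
F2 | step 8 | naphthalene-1,8-diyl (1R,2S,3R,4S)-3,4-bis(4-methoxy-3-methyl-2-oxo-2H-pyran-6-yl)-3,4-dimethylcyclobutane-1,2-dicarboxylate (cyclic diester, meso) | O4c1cccc2cccc(c12)OC(=O)[C@@H]1[C@H](C4=O)[C@@](C)(c2cc(OC)c(C)c(=O)o2)[C@@]1(C)c1cc(OC)c(C)c(=O)o1
F3 | step 8 | (1R,2S,3R,4S)-3,4-bis(4-methoxy-3-methyl-2-oxo-2H-pyran-6-yl)-3,4-dimethylcyclobutane-1,2-dicarboxylic acid (meso) | OC(=O)[C@@H]1[C@H](C(=O)O)[C@@](C)(c2cc(OC)c(C)c(=O)o2)[C@@]1(C)c1cc(OC)c(C)c(=O)o1
F4 | step 9 | (1R,2S,3R,4S)-4-(methoxycarbonyl)-2,3-bis(4-methoxy-3-methyl-2-oxo-2H-pyran-6-yl)-2,3-dimethylcyclobutane-1-carboxylic acid (enantiomer of 14) | COC(=O)[C@H]1[C@@H](C(=O)O)[C@](C)(c2cc(OC)c(C)c(=O)o2)[C@]1(C)c1cc(OC)c(C)c(=O)o1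
F5 | step 9 | (1S)-1-(4-methoxyphenyl)ethyl ester of 14 | COC(=O)[C@@H]1[C@H](C(=O)O[C@@H](C)c2ccc(OC)cc2)[C@@](C)(c2cc(OC)c(C)c(=O)o2)[C@@]1(C)c1cc(OC)c(C)c(=O)o1
F6 | step 9 | (1S)-1-(4-methoxyphenyl)ethyl ester of F4 | COC(=O)[C@H]1[C@@H](C(=O)O[C@@H](C)c2ccc(OC)cc2)[C@](C)(c2cc(OC)c(C)c(=O)o2)[C@]1(C)c1cc(OC)c(C)c(=O)o1
F7 | step 5 | 6-acetyl-4-methoxy-3-methyl-2H-pyran-2-one | CC(=O)c1cc(OC)c(C)c(=O)o1
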